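**Retrosynthetic overview**
- The target is the tri-O-benzyl ether of itself after a final global hydrogenolysis.
- Key disconnection: the C6(sp2)–CH2(sp3) bond, made from a 6-iodoflavanonol and a 4-benzyloxybenzyl radical (from the arylacetic acid, –CO2) under visible-light Ni/Ir catalysis.
- The C6 iodide comes from iodination ortho to the only free phenol (the chelated 5-OH) of 7,4'-di-O-benzylaromadendrin.
- No ring is constructed: the A/C chromanone rings, the B ring and both stereocentres (2R,3R, trans) are bought in (+)-aromadendrin and never touched; the fourth ring arrives intact in the benzyl unit.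

Assumption: (+)-aromadendrin ((2R,3R)-dihydrokaempferol) is purchased as the enantiopure natural product; all other reagents are catalogue chemicals.

**Step 1**
Reactants: 1, (+)-aromadendrin, (2R,3R)-3,5,7-trihydroxy-2-(4-hydroxyphenyl)chroman-4-one; 2, benzyl bromide
Product: 3, (2R,3R)-7-(benzyloxy)-2-[4-(benzyloxy)phenyl]-3,5-dihydroxychroman-4-one (7,4'-di-O-benzylaromadendrin)
Conditions: BnBr (2.2 equiv), K2CO3 (2.5 equiv), acetone, 50 °C, Ar
Reagents that add atoms: benzyl bromide, BrCc1ccccc1
Why: Williamson etherification alkylates only the two acidic phenols (7-OH para to the carbonyl, and 4'-OH), while the hydrogen-bonded 5-OH and the secondary 3-OH stay free; the mild carbonate conditions leave the thermodynamically preferred trans C2/C3 centres as bought.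

**Step 2**
Reactants: 3, 7,4'-di-O-benzylaromadendrin; 4, benzyltrimethylammonium dichloroiodate
Product: 5, (2R,3R)-7-(benzyloxy)-2-[4-(benzyloxy)phenyl]-3,5-dihydroxy-6-iodochroman-4-one
Conditions: BnMe3N·ICl2 (1.05 equiv), CaCO3, CH2Cl2–MeOH (5:2), rt, dark
Reagents that add atoms: benzyltrimethylammonium dichloroiodate, C[N+](C)(C)Cc1ccccc1.Cl[I-]Cl
Why: Electrophilic aromatic iodination goes ortho to the single free, chelated phenol (C6, between 5-OH and 7-OBn), the selectivity seen for 5-hydroxy-7-alkoxyflavones with this reagent (a direct flavanonol example is not known to me); the alkoxyphenyl rings are much less reactive and no stereocentre is involved.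

**Step 3**
Reactants: 5, the 6-iodide; 6, 4-(benzyloxy)phenylacetic acid
Product: 7, (2R,3R)-7-(benzyloxy)-6-[4-(benzyloxy)benzyl]-2-[4-(benzyloxy)phenyl]-3,5-dihydroxychroman-4-one
Conditions: 6 (2 equiv), Cs2CO3 (1 equiv), Ir[dF(CF3)ppy]2(dtbbpy)PF6 (2 mol %), NiCl2·glyme (10 mol %), dtbbpy (15 mol %), degassed DMF, 450 nm LEDs, rt, 24 h
Reagents that add atoms: 4-(benzyloxy)phenylacetic acid, OC(=O)Cc1ccc(OCc2ccccc2)cc1 (transfers the 4-benzyloxybenzyl group; CO2 is lost)
Why: Proposed new method: visible-light Ni/Ir decarboxylative benzylation of a doubly ortho-oxygenated aryl iodide that keeps its free chelated ortho-phenol and α-ketol — excited Ir(III) oxidises the caesium arylacetate to CO2 and the 4-benzyloxybenzyl radical, (dtbbpy)Ni(0) inserts into the weak C6–I bond, the radical is captured at nickel and the crowded Ni(III)(aryl)(benzyl) reductively eliminates the C6–CH2 bond while Ir(II) returns Ni(I) to Ni(0); using one carbonate per two acids gives only the carboxylate, so the 5-OH stays protonated and hydrogen-bonded rather than becoming an oxidisable phenolate, and no stereocentre is touched; the closest known reaction type is metallaphotoredox decarboxylative C(sp3)–C(sp2) arylation of carboxylic acids with aryl halides, not yet shown on flavonoid halides or on free-phenol, 2,6-dioxygenated iodoarenes.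

**Step 4**
Reactants: 7, the tri-O-benzyl ether
Product: 8, gericudranin E, (2R,3R)-3,5,7-trihydroxy-6-(4-hydroxybenzyl)-2-(4-hydroxyphenyl)chroman-4-one
Conditions: H2 (1 atm), 10% Pd/C, EtOAc–MeOH (1:1), rt
Reagents that add atoms: none
Why: Catalytic hydrogenolysis cleaves the three aryl benzyl ethers under neutral conditions, which avoids acid-promoted loss or migration of the p-hydroxybenzyl group; the diarylmethane, the aryl ketone and the cyclic C2–O1 ether survive at 1 atm and rt, and neither stereocentre is affected.

**Compound list**
1 | (+)-aromadendrin, (2R,3R)-3,5,7-trihydroxy-2-(4-hydroxyphenyl)chroman-4-one | O=C1c2c(cc(O)cc2O)O[C@H](c2ccc(O)cc2)[C@H]1O | starting material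
2 | benzyl bromide | BrCc1ccccc1 | starting material
3 | 7,4'-di-O-benzylaromadendrin | O=C1c2c(cc(OCc3ccccc3)cc2O)O[C@H](c2ccc(OCc3ccccc3)cc2)[C@H]1O | intermediate
4 | benzyltrimethylammonium dichloroiodate | C[N+](C)(C)Cc1ccccc1.Cl[I-]Cl | starting material
5 | 6-iodo-7,4'-di-O-benzylaromadendrin | O=C1c2c(cc(OCc3ccccc3)c(I)c2O)O[C@H](c2ccc(OCc3ccccc3)cc2)[C@H]1O | intermediate
6 | 4-(benzyloxy)phenylacetic acid | OC(=O)Cc1ccc(OCc2ccccc2)cc1 | starting material
7 | 6-[4-(benzyloxy)benzyl]-7,4'-di-O-benzylaromadendrin | O=C1c2c(cc(OCc3ccccc3)c(Cc3ccc(OCc4ccccc4)cc3)c2O)O[C@H](c2ccc(OCc3ccccc3)cc2)[C@H]1O | intermediate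
8 | gericudranin E | O=C1c2c(cc(O)c(Cc3ccc(O)cc3)c2O)O[C@H](c2ccc(O)cc2)[C@H]1O | target

**Total step count:** 4. **Longest linear sequence:** 4.

**Steps most likely to fail**
1. Step 3 (proposed new step). The Ni–aryl is flanked by OH and OBn, so radical capture may be slow and protodeiodination or bibenzyl formation may dominate. Fallback (known chemistry): Pd-catalysed Negishi coupling of 5 with 4-(benzyloxy)benzylzinc chloride (from the commercial benzyl chloride, Zn/LiCl) using Pd(OAc)2/SPhos in THF, a thermal two-electron cross-coupling that tolerates di-ortho substitution.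
2. Step 2. C6 versus C8 selectivity, or over-iodination, could erode on the flavanonol because the precedent is on flavones. Fallback: drop the halogen handle and use boron-templated ortho-specific hydroxybenzylation of 3 with 4-(benzyloxy)benzaldehyde and PhB(OH)2 (cat. EtCO2H, toluene, Dean–Stark), which forms a 1,3,2-benzodioxaborin anchored on O5 so only C6 is reachable, then ionic reduction with Et3SiH/TFA to give 7 directly (this bypasses steps 2–3).
3. Step 1. Carbonate base can open or epimerise the C-ring through the 4'-phenolate, oxidise the flavanonol to the flavonol, or over-alkylate. Fallback: change the protecting-group strategy to silyl ethers installed without carbonate (TIPSCl/imidazole for 7,4'-protection), use 4-(TIPSO)phenylacetic acid as the partner, and finish with HF·pyridine instead of hydrogenolysis.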